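**Retrosynth­etic overview**
1. The target is a depside of ring A (C1' depside carbonyl, C2' OH, C3' Me, C4' OMe, C5' Cl, C6' Me) and ring B (C1 CO2Me, C2 OH, C3 Me, C4 depside oxygen, C5 Me, C6 Me). The plan rests on the adjacent C4'(OMe)/C5'(Cl) pair of ring A, with C4' para to C1'.
2. Ring A is cut at C5'–C6' and C3'–C4' into a 4-acetoxy-3,6-dimethyl-2-pyranone-5-carboxylate, already esterified to ring B, and 2-chloro-1,1-dimethoxyethene; CO2 and methanol are lost on aromatisation.
3. The pyranone is cut into the ring B acetoacetate and methylmalonyl dichloride; the acetoacetate comes from the ring B phenol and a dioxinone, and ring B from atraric acid by C5 formylation and hydrogenolysis.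
4. Ring order: ring B (bought, completed at C5), then the pyranone ring, then ring A on the finished depside ester; both hydroxyls travel as acetates and are freed last.

Key step: step 8

Remark on the chemistry: the target is achiral; 10, 15 and 16 carry transient sp3 centres and are taken as stereoisomer mixtures, and methylmalonyl dichloride 9 is prepared fresh because it is moisture-sensitive.

**Route**

Step 1
Reactants: 1 methyl 2,4-dihydroxy-3,6-dimethylbenzoate (atraric acid)
Product: 2 methyl 5-formyl-2,4-dihydroxy-3,6-dimethylbenzoate
Conditions: Cl2CHOMe (1.5 equiv), TiCl4 (3 equiv), CH2Cl2, −10 °C to rt; then 1 M aq. HCl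
Reagents that add atoms: dichloromethyl methyl ether, ClC(Cl)OC; water, O
Why: Rieche formylation (Friedel–Crafts type) should go to C5, the only unsubstituted ring carbon, which is ortho to the C4 hydroxyl and para to the C2 hydroxyl, and the aqueous work-up releases the aldehyde.

Step 2
Reactants: 2 methyl 5-formyl-2,4-dihydroxy-3,6-dimethylbenzoate
Product: 4 methyl 2,4-dihydroxy-3,5,6-trimethylbenzoate, via benzylic alcohol 3 (not isolated)
Conditions: H2 (3 atm), 10% Pd/C, AcOH, conc. HCl (cat.), rt
Reagents that add atoms: none
Why: Catalytic hydrogenation of the aldehyde to 3 followed by acid-assisted benzylic C–O hydrogenolysis, eased by the ortho and para hydroxyls, should give the methyl group while the ester and the arene stay untouched.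

Step 3
Reactants: 4 methyl 2,4-dihydroxy-3,5,6-trimethylbenzoate; 5 2,2,6-trimethyl-4H-1,3-dioxin-4-one
Product: 7 methyl 2-hydroxy-3,5,6-trimethyl-4-(3-oxobutanoyloxy)benzoate, via acetylketene 6 (not isolated)
Conditions: 5 (1.1 equiv), xylene, 130 °C, acetone distilled off
Reagents that add atoms: none
Why: Thermal retro-[4+2] cleavage of 5 gives acetylketene 6, which should acetoacetylate the non-chelated C4 hydroxyl (acylketene trapping) while the C2 hydroxyl stays hydrogen-bonded to the ester carbonyl, and the fully substituted ring excludes a Pechmann-type closure.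

Step 4
Reactants: 8 methylmalonic acid
Product: 9 methylmalonyl dichloride
Conditions: SOCl2 (3 equiv), DMF (cat.), 50 °C; distillation under reduced pressure
Reagents that add atoms: thionyl chloride, O=S(Cl)Cl
Why: Standard conversion of a dicarboxylic acid into its dichloride with thionyl chloride under formamide catalysis, kept at moderate temperature to limit ketene formation.

Step 5
Reactants: 7 methyl 2-hydroxy-3,5,6-trimethyl-4-(3-oxobutanoyloxy)benzoate; 9 methylmalonyl dichloride
Product: 11 3-hydroxy-4-(methoxycarbonyl)-2,5,6-trimethylphenyl 4-hydroxy-3,6-dimethyl-2-oxo-2H-pyran-5-carboxylate, via C-acylated acid chloride 10 (not isolated)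
Conditions: 9 (1.2 equiv), toluene, 70 °C, N2 stream, no base
Reagents that add atoms: none
Why: Cyclocondensation of a β-keto ester with a malonyl dichloride to a 4-hydroxy-2-pyranone-5-carboxylate: the enol carbon of 7 is acylated to 10, the acetyl enol oxygen closes the lactone on the second acid chloride and the ring enolises, while the chelated C2 hydroxyl of ring B is a poor nucleophile without base.

Step 6
Reactants: 11 3-hydroxy-4-(methoxycarbonyl)-2,5,6-trimethylphenyl 4-hydroxy-3,6-dimethyl-2-oxo-2H-pyran-5-carboxylate
Product: 12 3-acetoxy-4-(methoxycarbonyl)-2,5,6-trimethylphenyl 4-acetoxy-3,6-dimethyl-2-oxo-2H-pyran-5-carboxylate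
Conditions: Ac2O (4 equiv), pyridine, DMAP (cat.), CH2Cl2, 0 °C to rt; cold dilute HCl wash
Reagents that add atoms: acetic anhydride, CC(=O)OC(C)=O
Why: DMAP-catalysed O-acetylation should take the acidic pyranone hydroxyl readily and also the chelated C2 hydroxyl of ring B, and the C3 methyl of the pyranone blocks the O-to-C acyl shift otherwise open to 4-acyloxy-2-pyranones.

Step 7
Reactants: 13 2-chloro-1,1,1-trimethoxyethane
Product: 14 2-chloro-1,1-dimethoxyethene
Conditions: TMSOTf (1.1 equiv), iPr2NEt (1.3 equiv), CH2Cl2, −20 °C to rt; pentane extraction, distillation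
Reagents that add atoms: none
Why: Dealcoholation of an orthoester to a ketene acetal: the silyl triflate removes one methoxy group as methoxytrimethylsilane and the hindered amine takes the α-proton, acidified by chlorine, from the dialkoxycarbenium ion.

Step 8
Reactants: 12 3-acetoxy-4-(methoxycarbonyl)-2,5,6-trimethylphenyl 4-acetoxy-3,6-dimethyl-2-oxo-2H-pyran-5-carboxylate; 14 2-chloro-1,1-dimethoxyethene
Product: 17 3-acetoxy-4-(methoxycarbonyl)-2,5,6-trimethylphenyl 2-acetoxy-5-chloro-4-methoxy-3,6-dimethylbenzoate, via bridged lactone 15 (not isolated), via dimethoxycyclohexadiene 16 (not isolated)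
Conditions: 14 (5 equiv), 2,6-di-tert-butyl-4-methylpyridine (0.1 equiv), mesitylene, sealed tube, 140–150 °C; then PPTS (cat.), toluene, 80 °C
Reagents that add atoms: none
Why: Proposed new method: the electron-poor pyranone 12 and the electron-rich ketene acetal 14 should combine in an inverse-electron-demand [4+2] cycloaddition, probably asynchronous, in which the chlorine-bearing nucleophilic carbon attacks pyranone C6 (β to the C5 aryl ester and vinylogous to the lactone carbonyl) and the acetal carbon then bonds to C3, giving the 2-oxabicyclo[2.2.2]octenone 15. Retro-[4+2] loss of CO2 from 15 gives diene 16, whose only aromatising path is 1,2-elimination of methanol across C4'–C5' (finished by the mild acid), so chlorine and one methoxy group are kept. The closest known reaction type is the cycloaddition of 2-pyranone-5-carboxylates with ketene acetals followed by decarboxylative aromatisation to 4-alkoxybenzoates; a pyranone methylated at both bonding termini with a halogenated ketene acetal goes beyond it, hence the excess of 14, the sealed vessel and the high temperature. Ring A is closed as a six-membered carbocycle by intermolecular [4+2] annulation (bonds C5'–C6' and C3'–C4') and becomes aromatic once the lactone bridge is lost. The sp3 centres of 15 and 16 vanish on aromatisation, so no stereocontrol is needed. The selectivity needed is regiochemical (chlorine next to C6', methoxy para to C1') and is secured by the polarity match between the nucleophilic carbon of 14 and C6 of the pyranone; excess 14 also traps the released methanol as orthoester 13, which spares the acetates.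

Step 9
Reactants: 17 3-acetoxy-4-(methoxycarbonyl)-2,5,6-trimethylphenyl 2-acetoxy-5-chloro-4-methoxy-3,6-dimethylbenzoate
Product: 18 3-hydroxy-4-(methoxycarbonyl)-2,5,6-trimethylphenyl 5-chloro-2-hydroxy-4-methoxy-3,6-dimethylbenzoate (target)
Conditions: K2CO3 (0.2 equiv), MeOH–THF, 0 °C to rt; NH4Cl quench
Reagents that add atoms: none
Why: Base-catalysed methanolysis (transesterification) should remove both aryl acetates, while the depside carbonyl is shielded by the C2' oxygen and C6' methyl on the acyl side and by the C3 and C5 methyls on the aryl side, and the methyl ester only exchanges with the solvent.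

**Compound list**
1 | methyl 2,4-dihydroxy-3,6-dimethylbenzoate (atraric acid) | COC(=O)c1c(C)cc(O)c(C)c1O | starting material
2 | methyl 5-formyl-2,4-dihydroxy-3,6-dimethylbenzoate | COC(=O)c1c(C)c(C=O)c(O)c(C)c1O | intermediate
3 | methyl 2,4-dihydroxy-5-(hydroxymethyl)-3,6-dimethylbenzoate | COC(=O)c1c(C)c(CO)c(O)c(C)c1O | intermediate (not isolated)
4 | methyl 2,4-dihydroxy-3,5,6-trimethylbenzoate | COC(=O)c1c(C)c(C)c(O)c(C)c1O | intermediate
5 | 2,2,6-trimethyl-4H-1,3-dioxin-4-one | CC1=CC(=O)OC(C)(C)O1 | starting material
6 | acetylketene (3-oxobut-1-en-1-one) | CC(=O)C=C=O | intermediate (not isolated)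
7 | methyl 2-hydroxy-3,5,6-trimethyl-4-(3-oxobutanoyloxy)benzoate | COC(=O)c1c(C)c(C)c(OC(=O)CC(C)=O)c(C)c1O | intermediate
8 | methylmalonic acid | CC(C(=O)O)C(=O)O | starting material
9 | methylmalonyl dichloride | CC(C(=O)Cl)C(=O)Cl | intermediate
10 | methyl 4-[(2-acetyl-5-chloro-4-methyl-3,5-dioxopentanoyl)oxy]-2-hydroxy-3,5,6-trimethylbenzoate (stereoisomer and tautomer mixture) | COC(=O)c1c(C)c(C)c(OC(=O)C(C(C)=O)C(=O)C(C)C(=O)Cl)c(C)c1O | intermediate (not isolated)
11 | 3-hydroxy-4-(methoxycarbonyl)-2,5,6-trimethylphenyl 4-hydroxy-3,6-dimethyl-2-oxo-2H-pyran-5-carboxylate | COC(=O)c1c(C)c(C)c(OC(=O)C2=C(C)OC(=O)C(C)=C2O)c(C)c1O | intermediate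
12 | 3-acetoxy-4-(methoxycarbonyl)-2,5,6-trimethylphenyl 4-acetoxy-3,6-dimethyl-2-oxo-2H-pyran-5-carboxylate | COC(=O)c1c(C)c(C)c(OC(=O)C2=C(C)OC(=O)C(C)=C2OC(C)=O)c(C)c1OC(C)=O | intermediate (key-step precursor)
13 | 2-chloro-1,1,1-trimethoxyethane | COC(CCl)(OC)OC | starting material
14 | 2-chloro-1,1-dimethoxyethene | COC(OC)=CCl | intermediate
15 | 3-acetoxy-4-(methoxycarbonyl)-2,5,6-trimethylphenyl 5-acetoxy-7-chloro-8,8-dimethoxy-1,4-dimethyl-3-oxo-2-oxabicyclo[2.2.2]oct-5-ene-6-carboxylate (racemic diastereomer mixture) | COC(=O)c1c(C)c(C)c(OC(=O)C2=C(OC(C)=O)C3(C)C(=O)OC2(C)C(Cl)C3(OC)OC)c(C)c1OC(C)=O | intermediate (not isolated)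
16 | 3-acetoxy-4-(methoxycarbonyl)-2,5,6-trimethylphenyl 6-acetoxy-3-chloro-4,4-dimethoxy-2,5-dimethylcyclohexa-1,5-diene-1-carboxylate (racemic) | COC(=O)c1c(C)c(C)c(OC(=O)C2=C(C)C(Cl)C(OC)(OC)C(C)=C2OC(C)=O)c(C)c1OC(C)=O | intermediate (not isolated)
17 | 3-acetoxy-4-(methoxycarbonyl)-2,5,6-trimethylphenyl 2-acetoxy-5-chloro-4-methoxy-3,6-dimethylbenzoate | COC(=O)c1c(C)c(C)c(OC(=O)c2c(C)c(Cl)c(OC)c(C)c2OC(C)=O)c(C)c1OC(C)=O | intermediate (key-step product)
18 | 3-hydroxy-4-(methoxycarbonyl)-2,5,6-trimethylphenyl 5-chloro-2-hydroxy-4-methoxy-3,6-dimethylbenzoate | COC(=O)c1c(C)c(C)c(OC(=O)c2c(C)c(Cl)c(OC)c(C)c2O)c(C)c1O | target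

**Step count and risks**

Total step count: 9. Longest linear sequence: 7 steps (steps 1, 2, 3, 5, 6, 8 and 9); steps 4 and 7 are side branches.

Steps most likely to fail:

1. Step 8 (bears the label). The cycloaddition may stall because both bonding termini of the pyranone carry methyl groups. The ketene acetal may also be used up by polymerisation or by acetyl transfer from the 4-acetoxy group before it adds. The fallback builds ring A by known arene chemistry and sets out from 1 and 4, coming back to the route at 18. Selective methylation of the non-chelated C4 hydroxyl of 1 (MeI, K2CO3, acetone, reflux) should give methyl 2-hydroxy-4-methoxy-3,6-dimethylbenzoate F1. Chlorination of its only free ring position with SO2Cl2 (CH2Cl2, 0 °C) should give methyl 5-chloro-2-hydroxy-4-methoxy-3,6-dimethylbenzoate F2. Saponification of the hindered ester (KOH, aqueous DMSO, 90 °C, then HCl) should give 5-chloro-2-hydroxy-4-methoxy-3,6-dimethylbenzoic acid F3. Condensation of this acid with 4 by trifluoroacetic anhydride in toluene at rt (mixed anhydride, classical depside esterification) should acylate the non-chelated C4 hydroxyl of 4 and give 18 directly.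

2. Step 5. Acylation of the enol oxygen or of the ring B C2 hydroxyl, and self-condensation of the acid chloride through its ketene, may outrun C-acylation and lactone closure. The fallback sets out from 7 and comes back at 11. Silylation with TMSOTf (2.2 equiv) and Et3N in CH2Cl2 at 0 °C should give methyl 3,5,6-trimethyl-2-(trimethylsilyloxy)-4-{[3-(trimethylsilyloxy)but-2-enoyl]oxy}benzoate F4, in which the phenol is masked and the keto ester is fixed as its silyl enol ether. Acylation of this enol ether with 9 in CH2Cl2 from −78 °C to rt, with loss of chlorotrimethylsilane, lactone closure and desilylation of the aryl ether by the hydrogen chloride formed, should give 11.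

3. Step 7. Ionisation of the orthoester without clean deprotonation may let the ketene acetal add to the dimethoxycarbenium ion, and the product may polymerise or hydrolyse during isolation. The fallback sets out from 13 (together with 12) and comes back at 17, without isolating the ketene acetal. Heating 12 with an excess of 13 and a catalytic amount of pivalic acid in mesitylene at 160 °C, with methanol distilled off, should form 14 in the flask by thermal dealcoholation and consume it at once in the cycloaddition of step 8.

**Further compounds**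
F1 | step 8 | methyl 2-hydroxy-4-methoxy-3,6-dimethylbenzoate | COC(=O)c1c(C)cc(OC)c(C)c1O
F2 | step 8 | methyl 5-chloro-2-hydroxy-4-methoxy-3,6-dimethylbenzoate | COC(=O)c1c(C)c(Cl)c(OC)c(C)c1O
F3 | step 8 | 5-chloro-2-hydroxy-4-methoxy-3,6-dimethylbenzoic acid | OC(=O)c1c(C)c(Cl)c(OC)c(C)c1O
F4 | step 5 | methyl 3,5,6-trimethyl-2-(trimethylsilyloxy)-4-{[3-(trimethylsilyloxy)but-2-enoyl]oxy}benzoate (E/Z mixture) | COC(=O)c1c(C)c(C)c(OC(=O)C=C(C)O[Si](C)(C)C)c(C)c1O[Si](C)(C)C
F0 | step 7 | none | none
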